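Readings and results are simulated for substances that don't exist, noise included.

- A ratio of 1.19 of target to starting material stands in Friday's run at its highest target reading, at 1.33 min; call this reading the peak ratio, your estimate of the selectivity factor between making target and over-reacting it.

| flask | starting material | reagent | second substrate | remark | time |
|---|---|---|---|---|---|
| Sunday's | 0.024 M | 0.024 M | 0.012 M | run made earlier |  |
| Friday's | 0.024 M | 0.054 M | 0.012 M | run made earlier |  |
| flask | 0.024 M | 0.0360 M | 0.0120 M |  | 10 min |

| run | time / min | target / % | starting material / % |
|---|---|---|---|
| Sunday's | 0.667 | 15.2 | 56.4 |
| Sunday's | 1.33 | 21.2 | 42.0 |
| Sunday's | 3.00 | 25.6 | 27.2 |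
| Sunday's | 6.00 | 26.4 | 17.5 |
| Friday's | 0.667 | 26.5 | 44.9 |
| Friday's | 1.33 | 30.9 | 26.0 |
| Friday's | 3.00 | 26.3 | 11.4 |
| Friday's | 6.00 | 14.3 | 4.0 |

(standard deviation of a reading: 0.5 percentage points)

- the analysis behind the earlier runs scatters by 0.5 percentage points, standard deviation
- on the list of suspects stand: starting material + reagent -> target; reagent + target -> over-reaction product; second substrate + reagent -> second product; starting material + second substrate -> cross product

- time up to 10 min at which target stands highest
- the amount of target, in percent of the starting material charged, at that time

- If the two suspect steps that touch target are at work, the reagent concentration multiplies both, each being pseudo-first-order in the other partner at a given moment, so it cancels where making equals using: at that point target equals the peak ratio times the starting material.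
- You can test this on Sunday's run, whose ratio climbs from 0.941 at 3.00 min to 1.51 at 6.00 min, passing the peak ratio just where its target readings flatten.
- The two runs then peak at different heights through the starting material present at the peak, about 22.2% on Sunday's against 26.0% on Friday's, because at the first reading target makes up 48.1% of the starting material that has reacted on Friday's, more than the 34.9% on Sunday's.
- Your flask's reagent lies 0.400 of the way from Sunday's charge to Friday's, so you interpolate 23.7% of starting material at the peak and reckon 28.2% of target, a little above the forecast.
- The forecast says 27.5% at 2.3 min, “then a slow fall”.
- The flask gives 28.8% at 2.31 min, which is 1.3 percentage points above the forecast's height.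

    starting material + reagent → target (k = 0.281 /M/s)
    reagent + target → over-reaction product (k = 0.229 /M/s)
    second substrate + reagent → second product (k = 0.330 /M/s)
    starting material + second substrate → cross product (k = 1.26 /M/s)

- In the flask, target is made 2.06 times as fast as it is used up, net, at 0.993 min, but 0.371 times as fast at 10.0 min, and the peak ratio set against the flask's 3.31 of target to starting material at that time gives 0.359. In the neighbour charged with 0.0090 M of reagent, that ratio at 10.0 min is 0.615, below the peak ratio, and its target at that time equals its highest value, 19.0%.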